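The C3–C4 ethano bridge of the dimethyldihydropyran ring, which links aromatic C4a of ring A to the quaternary C2, is treated as a hydrogenated cis-olefin and closed by ring-closing metathesis of an ortho-vinyl aryl 1,1-dimethylallyl ether (gem-dimethyl assistance). Naringenin supplies the whole C6–C3–C6 skeleton; its pyranone ring is a temporary ring that masks one ortho-hydroxyl of ring A and the enone. The same 1,1-dimethylallyl ether is placed on both rings in one operation: on ring A it closes the pyran by metathesis with a 6-vinyl group, on ring B a Claisen shift converts it into the prenyl group. Base-induced ring opening and one chemoselective hydrogenation complete the target.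

Key step: step 5

Remark: commercial racemic naringenin is assumed (its C2 stereocentre is erased in step 7 and the target is achiral). The iodination is drawn at C6; the C8 regioisomer would lead to the same chalcone 10, because ring opening makes the two ortho-hydroxyls of ring A equivalent.

Step 1
Reactants: 1 (±)-naringenin
Product: 2 (±)-6-iodonaringenin, 5,7-dihydroxy-2-(4-hydroxyphenyl)-6-iodochroman-4-one
Conditions: NIS (1.0 equiv), DMF, 0 °C to rt, dark
Reagents that add atoms: N-iodosuccinimide, O=C1CCC(=O)N1I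
Why: Electrophilic aromatic iodination should take place on the phloroglucinol-type ring A, far more nucleophilic than the mono-phenolic ring B, at the carbon flanked by 5-OH and 7-OH, one equivalent at low temperature limiting di-iodination; no stereocenter is created.

Step 2
Reactants: 2 (±)-6-iodonaringenin; 3 tributyl(vinyl)stannane
Product: 4 (±)-6-vinylnaringenin, 6-ethenyl-5,7-dihydroxy-2-(4-hydroxyphenyl)chroman-4-one
Conditions: Pd(PPh3)4 (5 mol%), DMF, 80 °C
Reagents that add atoms: none
Why: Stille cross-coupling runs under neutral conditions that tolerate the three free phenols and the base-sensitive flavanone, and it should replace iodine by the vinyl group whose inner carbon becomes C4 of the pyran ring.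

Step 3
Reactants: 4 (±)-6-vinylnaringenin; 5 3-chloro-3-methylbut-1-yne
Product: 6 (±)-6-ethenyl-5-hydroxy-7-(2-methylbut-3-yn-2-yloxy)-2-[4-(2-methylbut-3-yn-2-yloxy)phenyl]chroman-4-one
Conditions: 5 (2.4 equiv in total), K2CO3 (3 equiv), KI (cat.), CuI (cat.), acetone, 50 °C
Reagents that add atoms: 3-chloro-3-methylbut-1-yne (the second equivalent of 5, for the second phenol), CC(C)(Cl)C#C
Why: Williamson-type O-alkylation with the tertiary propargylic chloride (copper-assisted ionisation) consumes two molecules of 5, one for each free phenol (7-OH and 4'-OH), while 5-OH stays free because it is locked in a hydrogen bond to the C4 carbonyl; the mild temperature keeps the aryl propargyl ethers from rearranging.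

Step 4
Reactants: 6 (±)-6-vinylflavanone bis(2-methylbut-3-yn-2-yl) ether
Product: 7 (±)-6-ethenyl-5-hydroxy-7-(2-methylbut-3-en-2-yloxy)-2-[4-(2-methylbut-3-en-2-yloxy)phenyl]chroman-4-one
Conditions: H2 (1 atm), Pd/CaCO3 poisoned with Pb(OAc)2 (Lindlar catalyst), quinoline, EtOAc, rt, stopped after 2 equiv H2
Reagents that add atoms: none
Why: Lindlar semi-hydrogenation: both terminal alkynes are adsorbed and reduced far faster than any alkene on the lead-poisoned catalyst, so the two propargyl ethers should become 1,1-dimethylallyl ethers while the styrenyl vinyl group is kept.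

Step 5
Reactants: 7 (±)-6-vinylflavanone bis(1,1-dimethylallyl) ether
Product: 8 (±)-5-hydroxy-8,8-dimethyl-2-[4-(2-methylbut-3-en-2-yloxy)phenyl]-2,3-dihydro-4H,8H-pyrano[3,2-g]chromen-4-one
Conditions: second-generation Grubbs catalyst RuCl2(=CHPh)(PCy3)(H2IMes) (5 mol%), CH2Cl2 (0.005 M), 40 °C
Reagents that add atoms: none
Why: Ring-closing olefin metathesis: the ruthenium alkylidene engages one terminal olefin of ring A, and a [2+2] cycloaddition–cycloreversion sequence through a ruthenacyclobutane joins the styrenyl carbon (future C4) to the ether-side vinyl carbon (future C3) with loss of ethylene. The closest known reaction type is the metathesis closure of 2-vinylaryl allyl ethers to 2H-chromenes. The six-membered pyran ring closes between two terminal vinyl groups held ortho on ring A and gives the endocyclic cis C3=C4 olefin, the gem-dimethyl group at C2 (Thorpe–Ingold effect) and the escape of ethylene favouring closure. No stereocenter is created, and the C2 centre of the flavanone is untouched. The selectivity needed is chemoselectivity among three terminal olefins: only the 6-vinyl/7-ether pair can form an unstrained ring, whereas the ring-B 1,1-dimethylallyl ether has no partner within reach and, being flanked by a quaternary carbon, cross-metathesises only slowly at high dilution. The chelated 5-OH and the ketone should not interfere with the catalyst, and 40 °C is too low for a Claisen shift of either ether.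

Step 6
Reactants: 8 (±)-pyranoflavanone with ring-B 1,1-dimethylallyl ether
Product: 9 (±)-5-hydroxy-2-[4-hydroxy-3-(3-methylbut-2-en-1-yl)phenyl]-8,8-dimethyl-2,3-dihydro-4H,8H-pyrano[3,2-g]chromen-4-one
Conditions: toluene, 120 °C, sealed tube
Reagents that add atoms: none
Why: Aromatic Claisen rearrangement: the [3,3]-sigmatropic shift of the ring-B 1,1-dimethylallyl ether, followed by tautomerisation, transfers the allyl unit with transposition to an ortho carbon (both equivalent, para blocked), which should give the 3-methylbut-2-enyl group next to the freed 4'-OH without creating a stereocenter.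

Step 7
Reactants: 9 (±)-3'-prenyl pyranoflavanone
Product: 10 (E)-1-(5,7-dihydroxy-2,2-dimethyl-2H-chromen-6-yl)-3-[4-hydroxy-3-(3-methylbut-2-en-1-yl)phenyl]prop-2-en-1-one
Conditions: KOH (10% aq), EtOH, rt, argon; then poured into ice-cold 1 M HCl
Reagents that add atoms: none
Why: Base-induced flavanone–chalcone isomerisation: E1cB (retro-oxa-Michael) opening of ring C through the C3 enolate is driven by the delocalised chalcone phenoxide, the E-enone forms under thermodynamic control, the C2 stereocentre is erased, and inverse quench into cold acid should protonate the phenoxides before ring closure can recur.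

Step 8
Reactants: 10 pyranochalcone
Product: 11 1-(5,7-dihydroxy-2,2-dimethylchroman-6-yl)-3-[4-hydroxy-3-(3-methylbut-2-en-1-yl)phenyl]propan-1-one (target)
Conditions: H2 (1 atm), RhCl(PPh3)3 (10 mol%), toluene/THF, rt, stopped after 2 equiv H2
Reagents that add atoms: none
Why: Homogeneous hydrogenation with Wilkinson's catalyst RhCl(PPh3)3 should saturate the cis-disubstituted C3=C4 olefin of the chromene and the disubstituted enone olefin, whereas the trisubstituted prenyl olefin binds too poorly to rhodium to be reduced at a comparable rate, and ketone and aryl ethers are inert.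

Compound list

1 | (±)-naringenin, 5,7-dihydroxy-2-(4-hydroxyphenyl)chroman-4-one | O=C1CC(c2ccc(O)cc2)Oc2cc(O)cc(O)c21 | starting material
2 | (±)-6-iodonaringenin, 5,7-dihydroxy-2-(4-hydroxyphenyl)-6-iodochroman-4-one | O=C1CC(c2ccc(O)cc2)Oc2cc(O)c(I)c(O)c21 | intermediate
3 | tributyl(vinyl)stannane | C=C[Sn](CCCC)(CCCC)CCCC | starting material
4 | (±)-6-vinylnaringenin, 6-ethenyl-5,7-dihydroxy-2-(4-hydroxyphenyl)chroman-4-one | O=C1CC(c2ccc(O)cc2)Oc2cc(O)c(C=C)c(O)c21 | intermediate
5 | 3-chloro-3-methylbut-1-yne | CC(C)(Cl)C#C | starting material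
6 | (±)-6-ethenyl-5-hydroxy-7-(2-methylbut-3-yn-2-yloxy)-2-[4-(2-methylbut-3-yn-2-yloxy)phenyl]chroman-4-one | O=C1CC(c2ccc(OC(C)(C)C#C)cc2)Oc2cc(OC(C)(C)C#C)c(C=C)c(O)c21 | intermediate
7 | (±)-6-ethenyl-5-hydroxy-7-(2-methylbut-3-en-2-yloxy)-2-[4-(2-methylbut-3-en-2-yloxy)phenyl]chroman-4-one | O=C1CC(c2ccc(OC(C)(C)C=C)cc2)Oc2cc(OC(C)(C)C=C)c(C=C)c(O)c21 | intermediate
8 | (±)-5-hydroxy-8,8-dimethyl-2-[4-(2-methylbut-3-en-2-yloxy)phenyl]-2,3-dihydro-4H,8H-pyrano[3,2-g]chromen-4-one | O=C1CC(c2ccc(OC(C)(C)C=C)cc2)Oc2cc3OC(C)(C)C=Cc3c(O)c21 | intermediate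
9 | (±)-5-hydroxy-2-[4-hydroxy-3-(3-methylbut-2-en-1-yl)phenyl]-8,8-dimethyl-2,3-dihydro-4H,8H-pyrano[3,2-g]chromen-4-one | O=C1CC(c2ccc(O)c(CC=C(C)C)c2)Oc2cc3OC(C)(C)C=Cc3c(O)c21 | intermediate
10 | (E)-1-(5,7-dihydroxy-2,2-dimethyl-2H-chromen-6-yl)-3-[4-hydroxy-3-(3-methylbut-2-en-1-yl)phenyl]prop-2-en-1-one | CC(C)=CCc1cc(/C=C/C(=O)c2c(O)cc3OC(C)(C)C=Cc3c2O)ccc1O | intermediate
11 | 1-(5,7-dihydroxy-2,2-dimethylchroman-6-yl)-3-[4-hydroxy-3-(3-methylbut-2-en-1-yl)phenyl]propan-1-one | CC(C)=CCc1cc(CCC(=O)c2c(O)cc3c(c2O)CCC(C)(C)O3)ccc1O | target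

Total step count: 8
Longest linear sequence: 8 steps (1 to 11)

Steps most likely to fail

Step 8. The rate gap between hydrogenation of the two conjugated disubstituted olefins and of the trisubstituted prenyl olefin may be too small, so over-reduction can set in before the enone is consumed. The chalcone may also close back to a flavanone, which withdraws the enone from reduction. The fallback saturates the pyran olefin before the prenyl group exists; it sets out from 4 and comes back at 11.
- Compound 4 is etherified once, at the more acidic 7-OH, with 5 (1 equiv, K2CO3, KI, CuI, acetone) to give (±)-6-ethenyl-5-hydroxy-2-(4-hydroxyphenyl)-7-(2-methylbut-3-yn-2-yloxy)chroman-4-one F1.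
- Lindlar semi-hydrogenation gives (±)-6-ethenyl-5-hydroxy-2-(4-hydroxyphenyl)-7-(2-methylbut-3-en-2-yloxy)chroman-4-one F2.
- Ring-closing metathesis as in step 5 gives (±)-5-hydroxy-2-(4-hydroxyphenyl)-8,8-dimethyl-2,3-dihydro-4H,8H-pyrano[3,2-g]chromen-4-one F3, which is not isolated.
- Hydrogen is admitted to the same flask, with the ruthenium residue as hydrogenation catalyst, to give (±)-5-hydroxy-2-(4-hydroxyphenyl)-8,8-dimethyl-2,3,7,8-tetrahydro-4H,6H-pyrano[3,2-g]chromen-4-one F4.
- Its only unchelated phenol is etherified with 5 to give (±)-5-hydroxy-8,8-dimethyl-2-[4-(2-methylbut-3-yn-2-yloxy)phenyl]-2,3,7,8-tetrahydro-4H,6H-pyrano[3,2-g]chromen-4-one F5.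
- Lindlar reduction gives (±)-5-hydroxy-8,8-dimethyl-2-[4-(2-methylbut-3-en-2-yloxy)phenyl]-2,3,7,8-tetrahydro-4H,6H-pyrano[3,2-g]chromen-4-one F6.
- Claisen rearrangement gives (±)-5-hydroxy-2-[4-hydroxy-3-(3-methylbut-2-en-1-yl)phenyl]-8,8-dimethyl-2,3,7,8-tetrahydro-4H,6H-pyrano[3,2-g]chromen-4-one F7.
- KOH followed by a cold acid quench opens ring C to (E)-1-(5,7-dihydroxy-2,2-dimethylchroman-6-yl)-3-[4-hydroxy-3-(3-methylbut-2-en-1-yl)phenyl]prop-2-en-1-one F8.
- In F8 the enone is the only olefin to be reduced, and H2 with RhCl(PPh3)3 should give 11.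

Step 7. The 2',6'-dihydroxychalcone may cyclise back to the flavanone during neutralisation and handling, and prolonged contact with strong base may cause retro-aldol cleavage. The fallback traps the phenoxides as they form; it sets out from 9 and comes back at 11.
- Heating 9 with Ac2O and NaOAc at 120 °C should open ring C and acetylate all three phenols, giving (E)-1-(5,7-diacetoxy-2,2-dimethyl-2H-chromen-6-yl)-3-[4-acetoxy-3-(3-methylbut-2-en-1-yl)phenyl]prop-2-en-1-one F9, which cannot recyclise.
- Hydrogenation with RhCl(PPh3)3 gives 1-(5,7-diacetoxy-2,2-dimethylchroman-6-yl)-3-[4-acetoxy-3-(3-methylbut-2-en-1-yl)phenyl]propan-1-one F10.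
- K2CO3 in MeOH removes the acetates to give 11.

Step 3. The tertiary propargylic chloride may be lost by elimination, the 7-OH next to the vinyl group may alkylate incompletely, and base-induced opening of ring C may expose a further phenoxide. The fallback avoids alkynes altogether; it sets out from 4 and comes back at 7, replacing steps 3 and 4. Decarboxylative O-allylation with tert-butyl 2-methylbut-3-en-2-yl carbonate (two equivalents), catalysed by zerovalent palladium (Pd(PPh3)4, THF, 0 °C), should attach the 1,1-dimethylallyl groups directly to 7-OH and 4'-OH, the phenoxide attacking the more substituted allyl terminus under kinetic control. This detour makes no new compound (F0).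

Further compounds

F1 | step 8 | (±)-6-ethenyl-5-hydroxy-2-(4-hydroxyphenyl)-7-(2-methylbut-3-yn-2-yloxy)chroman-4-one | O=C1CC(c2ccc(O)cc2)Oc2cc(OC(C)(C)C#C)c(C=C)c(O)c21
F2 | step 8 | (±)-6-ethenyl-5-hydroxy-2-(4-hydroxyphenyl)-7-(2-methylbut-3-en-2-yloxy)chroman-4-one | O=C1CC(c2ccc(O)cc2)Oc2cc(OC(C)(C)C=C)c(C=C)c(O)c21
F3 | step 8 | (±)-5-hydroxy-2-(4-hydroxyphenyl)-8,8-dimethyl-2,3-dihydro-4H,8H-pyrano[3,2-g]chromen-4-one | O=C1CC(c2ccc(O)cc2)Oc2cc3OC(C)(C)C=Cc3c(O)c21
F4 | step 8 | (±)-5-hydroxy-2-(4-hydroxyphenyl)-8,8-dimethyl-2,3,7,8-tetrahydro-4H,6H-pyrano[3,2-g]chromen-4-one | O=C1CC(c2ccc(O)cc2)Oc2cc3OC(C)(C)CCc3c(O)c21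
F5 | step 8 | (±)-5-hydroxy-8,8-dimethyl-2-[4-(2-methylbut-3-yn-2-yloxy)phenyl]-2,3,7,8-tetrahydro-4H,6H-pyrano[3,2-g]chromen-4-one | O=C1CC(c2ccc(OC(C)(C)C#C)cc2)Oc2cc3OC(C)(C)CCc3c(O)c21
F6 | step 8 | (±)-5-hydroxy-8,8-dimethyl-2-[4-(2-methylbut-3-en-2-yloxy)phenyl]-2,3,7,8-tetrahydro-4H,6H-pyrano[3,2-g]chromen-4-one | O=C1CC(c2ccc(OC(C)(C)C=C)cc2)Oc2cc3OC(C)(C)CCc3c(O)c21
F7 | step 8 | (±)-5-hydroxy-2-[4-hydroxy-3-(3-methylbut-2-en-1-yl)phenyl]-8,8-dimethyl-2,3,7,8-tetrahydro-4H,6H-pyrano[3,2-g]chromen-4-one | O=C1CC(c2ccc(O)c(CC=C(C)C)c2)Oc2cc3OC(C)(C)CCc3c(O)c21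
F8 | step 8 | (E)-1-(5,7-dihydroxy-2,2-dimethylchroman-6-yl)-3-[4-hydroxy-3-(3-methylbut-2-en-1-yl)phenyl]prop-2-en-1-one | CC(C)=CCc1cc(/C=C/C(=O)c2c(O)cc3OC(C)(C)CCc3c2O)ccc1O
F9 | step 7 | (E)-1-(5,7-diacetoxy-2,2-dimethyl-2H-chromen-6-yl)-3-[4-acetoxy-3-(3-methylbut-2-en-1-yl)phenyl]prop-2-en-1-one | CC(C)=CCc1cc(/C=C/C(=O)c2c(OC(C)=O)cc3OC(C)(C)C=Cc3c2OC(C)=O)ccc1OC(C)=O
F10 | step 7 | 1-(5,7-diacetoxy-2,2-dimethylchroman-6-yl)-3-[4-acetoxy-3-(3-methylbut-2-en-1-yl)phenyl]propan-1-one | CC(C)=CCc1cc(CCC(=O)c2c(OC(C)=O)cc3OC(C)(C)CCc3c2OC(C)=O)ccc1OC(C)=O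
F0 | step 3 | none | none
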